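The disconnection is the bond between the chain CH2 and the vinylic carbon that bears CH2OH. The five atoms O(carbinol)–CH–CH2–CH=C(CH2OH) of the (Z)-alkene and its homoallylic carbinol are read as a ring-opened 2,3-dihydrofuran. In the key step the alkylcopper of the cyclohexenyl chain and an α-lithiated (R)-2-(3-furyl)-2,3-dihydrofuran form a cuprate. Its 1,2-metalate rearrangement makes this bond with inversion at the ring sp2 carbon, releases the ring oxygen as the carbinol and fixes the olefin geometry. Carboxylation of the resulting alkenylcopper adds the future CH2OH carbon and closes a dihydropyranone. The furan is the latent butenolide.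

Key step: step 6

Remark: the lactol carbon of 22 is lost in step 9, so 22 is taken as a mixture of epimers at that carbon; the facial sense of step 4 is assigned by analogy with aryl aldehydes.

Step 1
Reactants: 1 dihydro-β-ionone [4-(2,6,6-trimethylcyclohex-1-en-1-yl)butan-2-one]
Product: 3 2-(but-3-yn-1-yl)-1,3,3-trimethylcyclohex-1-ene, via enol phosphate 2 (not isolated)
Conditions: LDA (1.1 equiv), THF, −78 °C; ClP(O)(OEt)2, −78 °C → rt; then LDA (2.3 equiv), THF, −78 °C → rt; H2O
Reagents that add atoms: none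
Why: Kinetic deprotonation at the methyl group gives the terminal enol phosphate, from which excess LDA eliminates diethyl phosphate to the terminal alkyne (methyl ketone to alkyne conversion via an enol phosphate).

Step 2
Reactants: 3 2-(but-3-yn-1-yl)-1,3,3-trimethylcyclohex-1-ene
Product: 6 (3E)-4-methyl-6-(2,6,6-trimethylcyclohex-1-en-1-yl)hex-3-en-1-ol, via alkenylalane 4 (not isolated), via lithium alanate 5 (not isolated)
Conditions: Me3Al (2 equiv), Cp2ZrCl2 (cat.), (CH2Cl)2, rt; evaporate; n-BuLi, hexane, 0 °C; ethylene oxide, THF, −30 °C → rt; cold 1 M HCl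
Reagents that add atoms: trimethylaluminium C[Al](C)C; ethylene oxide C1CO1
Why: Zirconium-catalysed syn-methylalumination of the terminal alkyne (Negishi carboalumination) places Me and Al cis, and the derived alanate should open ethylene oxide with retention at the alkenyl carbon, so the (E)-trisubstituted alkene is set by the syn addition.

Step 3
Reactants: 6 (3E)-4-methyl-6-(2,6,6-trimethylcyclohex-1-en-1-yl)hex-3-en-1-ol
Product: 7 2-[(3E)-6-iodo-3-methylhex-3-en-1-yl]-1,3,3-trimethylcyclohex-1-ene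
Conditions: I2, PPh3, imidazole, CH2Cl2, 0 °C → rt
Reagents that add atoms: iodine II
Why: Appel-type iodination of a primary alcohol proceeds by SN2 displacement of the alkoxyphosphonium ion and should leave both alkenes untouched.

Step 4
Reactants: 8 furan-3-carbaldehyde
Product: 10 (1R)-1-(furan-3-yl)but-3-yn-1-ol, via borate ester 9 (not isolated)
Conditions: allenylboronic acid pinacol ester (1.5 equiv), (R)-TRIP (5 mol %), 4 Å MS, toluene, −20 °C; aqueous work-up
Reagents that add atoms: allenylboronic acid pinacol ester C=C=CB1OC(C)(C)C(C)(C)O1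
Why: Chiral phosphoric acid-catalysed propargylation of an aromatic aldehyde by an allenylboronate through a closed six-membered SE2' transition state, in which the (R)-catalyst is expected to direct attack to the Re face and give the (R)-carbinol (the enantiomeric catalyst is taken should the sense prove opposite).

Step 5
Reactants: 10 (1R)-1-(furan-3-yl)but-3-yn-1-ol
Product: 12 tributyl[(5R)-5-(furan-3-yl)-4,5-dihydrofuran-2-yl]stannane, via vinylmolybdate 11 (not isolated)
Conditions: (Et3N)Mo(CO)5 [from Mo(CO)6, Et3N, Et2O, hν], Bu3SnOTf, Et3N, Et2O, rt; chromatography on Et3N-deactivated silica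
Reagents that add atoms: tributyltin triflate CCCC[Sn](CCCC)(CCCC)OS(=O)(=O)C(F)(F)F
Why: Molybdenum-promoted endo-cycloisomerisation of a 1-alkyn-4-ol through a metal vinylidene should give an anionic 2-metallated dihydrofuran that the tin electrophile traps at carbon (alkynol cycloisomerisation with stannyl trapping), the carbinol stereocentre not being involved.

Step 6
Reactants: 7 2-[(3E)-6-iodo-3-methylhex-3-en-1-yl]-1,3,3-trimethylcyclohex-1-ene; 12 tributyl[(5R)-5-(furan-3-yl)-4,5-dihydrofuran-2-yl]stannane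
Product: 19 (6R)-6-(furan-3-yl)-3-[(3E)-4-methyl-6-(2,6,6-trimethylcyclohex-1-en-1-yl)hex-3-en-1-yl]-5,6-dihydro-2H-pyran-2-one, via alkyllithium 13 (not isolated), via alkylcopper 14 (not isolated), via lithiated dihydrofuran 15 (not isolated), via mixed cuprate 16 (not isolated), via alkenylcopper alkoxide 17 (not isolated), via hydroxy acid 18 (not isolated)
Conditions: (a) 7, t-BuLi (2 equiv), Et2O, −78 °C; CuBr·SMe2, Et2O/Me2S, −78 °C; (b) 12, n-BuLi, THF, −78 °C; add (b) to (a), −78 °C → rt; (c) CO2 (g), P(OEt)3 (cat.), DMPU, −40 °C → rt; 1 M HCl; PPTS (cat.), CH2Cl2, rt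
Reagents that add atoms: carbon dioxide O=C=O
Why: Iodine–lithium exchange on 7 and tin–lithium exchange on 12 give two carbanions that are joined on copper(I) as cuprate 16; on warming, the alkyl group should migrate from copper to the α-alkoxyalkenyl carbon anti to its C–O bond, which breaks and releases the ring oxygen as the alkoxide (copper-mediated 1,2-metalate rearrangement, the closest known type being the cuprate ring opening of 5-lithio-2,3-dihydrofurans). Because the migration inverts the sp2 carbon, the new chain ends up trans and copper cis to the CH2–CH(O) arm, and carboxylation of the C–Cu bond with retention (carboxylation of an alkenylcopper) should therefore give the (Z)-hydroxy acid 18. The only ring closed is the dihydropyranone, by 6-exo-trig lactonisation of 18, which only this olefin geometry allows. No stereocentre is formed: the (R)-carbinol carbon is carried from 12 untouched, since the C–O bond that breaks is the one at the vinylic carbon. The step needs transfer of the chain alkyl group alone, which is secured by its being the only alkyl ligand on copper. It also needs the furan C–H bonds left alone, which is secured by generating 15 through tin–lithium exchange at −78 °C instead of deprotonation.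

Step 7
Reactants: 19 (6R)-6-(furan-3-yl)-3-[(3E)-4-methyl-6-(2,6,6-trimethylcyclohex-1-en-1-yl)hex-3-en-1-yl]-5,6-dihydro-2H-pyran-2-one
Product: 20 (1R,3Z,7E)-1-(furan-3-yl)-4-(hydroxymethyl)-8-methyl-10-(2,6,6-trimethylcyclohex-1-en-1-yl)deca-3,7-dien-1-ol
Conditions: DIBAL-H (4 equiv), CH2Cl2, −78 → 0 °C; aq. Rochelle salt
Reagents that add atoms: none
Why: Excess DIBAL-H should reduce the α,β-unsaturated δ-lactone by 1,2-hydride addition through the lactol to the allylic alcohol and free the secondary alcohol, so the ring-fixed geometry is delivered as the (Z)-alkene while the furan and the other alkenes are inert.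

Step 8
Reactants: 20 (1R,3Z,7E)-1-(furan-3-yl)-4-(hydroxymethyl)-8-methyl-10-(2,6,6-trimethylcyclohex-1-en-1-yl)deca-3,7-dien-1-ol
Product: 22 5-hydroxy-4-[(1R,3Z,7E)-1-hydroxy-4-(hydroxymethyl)-8-methyl-10-(2,6,6-trimethylcyclohex-1-en-1-yl)deca-3,7-dien-1-yl]furan-2(5H)-one, via furan endoperoxide 21 (not isolated)
Conditions: O2, hν (visible), polymer-bound Rose Bengal (cat.), i-Pr2NEt, CH2Cl2, −78 °C
Reagents that add atoms: oxygen O=O
Why: [4+2] cycloaddition of singlet oxygen to the furan, expected to outpace the ene reaction of the chain alkenes at −78 °C, gives endoperoxide 21, from which the hindered base should remove the less hindered bridgehead proton remote from the substituent (Kornblum–DeLaMare-type fragmentation) and so place the carbonyl on the unsubstituted side.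

Step 9
Reactants: 22 5-hydroxy-4-[(1R,3Z,7E)-1-hydroxy-4-(hydroxymethyl)-8-methyl-10-(2,6,6-trimethylcyclohex-1-en-1-yl)deca-3,7-dien-1-yl]furan-2(5H)-one
Product: 24 4-[(1R,3Z,7E)-1-hydroxy-4-(hydroxymethyl)-8-methyl-10-(2,6,6-trimethylcyclohex-1-en-1-yl)deca-3,7-dien-1-yl]furan-2(5H)-one, via seco hydroxy acid 23 (not isolated)
Conditions: NaBH4, MeOH/THF, 0 °C; then 1 M HCl, rt
Reagents that add atoms: none
Why: Borohydride should reduce the aldehyde of the ring-opened form of the γ-hydroxybutenolide, and the resulting 4-hydroxybutenoic acid 23 relactonises on acidification to the butenolide (reduction of a pseudo-acid lactol), leaving the carbinol stereocentre and all alkenes unchanged.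

Compound list
1 | dihydro-β-ionone, 4-(2,6,6-trimethylcyclohex-1-en-1-yl)butan-2-one | CC(=O)CCC1=C(C)CCCC1(C)C | starting material
2 | diethyl 4-(2,6,6-trimethylcyclohex-1-en-1-yl)but-1-en-2-yl phosphate | C=C(CCC1=C(C)CCCC1(C)C)OP(=O)(OCC)OCC | intermediate (not isolated)
3 | 2-(but-3-yn-1-yl)-1,3,3-trimethylcyclohex-1-ene | C#CCCC1=C(C)CCCC1(C)C | intermediate
4 | dimethyl[(1E)-2-methyl-4-(2,6,6-trimethylcyclohex-1-en-1-yl)but-1-en-1-yl]alane | CC1=C(CC/C(C)=C/[Al](C)C)C(C)(C)CCC1 | intermediate (not isolated)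
5 | lithium butyl(dimethyl)[(1E)-2-methyl-4-(2,6,6-trimethylcyclohex-1-en-1-yl)but-1-en-1-yl]alanate | [Li+].CCCC[Al-](C)(C)/C=C(\C)CCC1=C(C)CCCC1(C)C | intermediate (not isolated)
6 | (3E)-4-methyl-6-(2,6,6-trimethylcyclohex-1-en-1-yl)hex-3-en-1-ol | CC1=C(CC/C(C)=C/CCO)C(C)(C)CCC1 | intermediate
7 | 2-[(3E)-6-iodo-3-methylhex-3-en-1-yl]-1,3,3-trimethylcyclohex-1-ene | CC1=C(CC/C(C)=C/CCI)C(C)(C)CCC1 | intermediate
8 | furan-3-carbaldehyde | O=Cc1ccoc1 | starting material
9 | 2-{[(1R)-1-(furan-3-yl)but-3-yn-1-yl]oxy}-4,4,5,5-tetramethyl-1,3,2-dioxaborolane | C#CC[C@@H](OB1OC(C)(C)C(C)(C)O1)c1ccoc1 | intermediate (not isolated)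
10 | (1R)-1-(furan-3-yl)but-3-yn-1-ol | C#CC[C@@H](O)c1ccoc1 | intermediate
11 | triethylammonium pentacarbonyl[(5R)-5-(furan-3-yl)-4,5-dihydrofuran-2-yl]molybdate | CC[NH+](CC)CC.O=C=[Mo-](=C=O)(=C=O)(=C=O)(=C=O)C1=CC[C@H](c2ccoc2)O1 | intermediate (not isolated)
12 | tributyl[(5R)-5-(furan-3-yl)-4,5-dihydrofuran-2-yl]stannane | CCCC[Sn](CCCC)(CCCC)C1=CC[C@H](c2ccoc2)O1 | intermediate
13 | [(3E)-4-methyl-6-(2,6,6-trimethylcyclohex-1-en-1-yl)hex-3-en-1-yl]lithium | CC1=C(CC/C(C)=C/CC[Li])C(C)(C)CCC1 | intermediate (not isolated)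
14 | [(3E)-4-methyl-6-(2,6,6-trimethylcyclohex-1-en-1-yl)hex-3-en-1-yl]copper | CC1=C(CC/C(C)=C/CC[Cu])C(C)(C)CCC1 | intermediate (not isolated)
15 | [(5R)-5-(furan-3-yl)-4,5-dihydrofuran-2-yl]lithium | [Li]C1=CC[C@H](c2ccoc2)O1 | intermediate (not isolated)
16 | lithium [(5R)-5-(furan-3-yl)-4,5-dihydrofuran-2-yl][(3E)-4-methyl-6-(2,6,6-trimethylcyclohex-1-en-1-yl)hex-3-en-1-yl]cuprate | [Li+].CC1=C(CC/C(C)=C/CC[Cu-]C2=CC[C@H](c3ccoc3)O2)C(C)(C)CCC1 | intermediate (not isolated)
17 | lithium (1R,3Z,7E)-4-cuprio-1-(furan-3-yl)-8-methyl-10-(2,6,6-trimethylcyclohex-1-en-1-yl)deca-3,7-dien-1-olate (Cu cis to the CH2–CH(O) arm) | [Li+].CC1=C(CC/C(C)=C/CC/C([Cu])=C/C[C@@H]([O-])c2ccoc2)C(C)(C)CCC1 | intermediate (not isolated)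
18 | (2Z,5R)-5-(furan-3-yl)-5-hydroxy-2-[(3E)-4-methyl-6-(2,6,6-trimethylcyclohex-1-en-1-yl)hex-3-en-1-yl]pent-2-enoic acid | CC1=C(CC/C(C)=C/CC/C(=C/C[C@@H](O)c2ccoc2)C(=O)O)C(C)(C)CCC1 | intermediate (not isolated)
19 | (6R)-6-(furan-3-yl)-3-[(3E)-4-methyl-6-(2,6,6-trimethylcyclohex-1-en-1-yl)hex-3-en-1-yl]-5,6-dihydro-2H-pyran-2-one | CC1=C(CC/C(C)=C/CCC2=CC[C@H](c3ccoc3)OC2=O)C(C)(C)CCC1 | intermediate
20 | (1R,3Z,7E)-1-(furan-3-yl)-4-(hydroxymethyl)-8-methyl-10-(2,6,6-trimethylcyclohex-1-en-1-yl)deca-3,7-dien-1-ol | CC1=C(CC/C(C)=C/CC/C(=C/C[C@@H](O)c2ccoc2)CO)C(C)(C)CCC1 | intermediate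
21 | furan endoperoxide of 20 (2,3,7-trioxabicyclo[2.2.1]hept-5-ene carrying the side chain on C5) | CC1=C(CC/C(C)=C/CC/C(=C/C[C@@H](O)C2=CC3OOC2O3)CO)C(C)(C)CCC1 | intermediate (not isolated)
22 | 5-hydroxy-4-[(1R,3Z,7E)-1-hydroxy-4-(hydroxymethyl)-8-methyl-10-(2,6,6-trimethylcyclohex-1-en-1-yl)deca-3,7-dien-1-yl]furan-2(5H)-one (epimers at C5) | CC1=C(CC/C(C)=C/CC/C(=C/C[C@@H](O)C2=CC(=O)OC2O)CO)C(C)(C)CCC1 | intermediate
23 | 4-hydroxy-3-[(1R,3Z,7E)-1-hydroxy-4-(hydroxymethyl)-8-methyl-10-(2,6,6-trimethylcyclohex-1-en-1-yl)deca-3,7-dien-1-yl]but-2-enoic acid (CH2OH cis to CO2H) | CC1=C(CC/C(C)=C/CC/C(=C/C[C@@H](O)/C(CO)=C/C(=O)O)CO)C(C)(C)CCC1 | intermediate (not isolated)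
24 | 4-[(1R,3Z,7E)-1-hydroxy-4-(hydroxymethyl)-8-methyl-10-(2,6,6-trimethylcyclohex-1-en-1-yl)deca-3,7-dien-1-yl]furan-2(5H)-one | CC1=C(CC/C(C)=C/CC/C(=C/C[C@@H](O)C2=CC(=O)OC2)CO)C(C)(C)CCC1 | target

Total step count: 9. Longest linear sequence: 7 steps (1, 2, 3, 6, 7, 8, 9).

Steps most likely to fail

Step 6. The alkenylcopper formed after the migration may be carboxylated too slowly, so that it is simply protonated on work-up and the one-carbon unit is not installed. The fallback sets out from 7 and 12 and returns at 19. The same cuprate rearrangement is quenched with iodine (THF, −78 → 0 °C), a trap that alkenylcopper species accept readily, to give (1R,3Z,7E)-1-(furan-3-yl)-4-iodo-8-methyl-10-(2,6,6-trimethylcyclohex-1-en-1-yl)deca-3,7-dien-1-ol F1. Palladium-catalysed carbonylative lactonisation of this iodoalkenol (CO 1 atm, Pd(PPh3)4 cat., Et3N, THF/MeCN, 50 °C) then closes the dihydropyranone 19, the carbonyl carbon now coming from CO by acylpalladium capture of the homoallylic hydroxyl.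

Step 5. Protonation of the vinylmolybdate may outrun its stannylation, which would give the tin-free dihydrofuran, and direct lithiation of that compound would compete with metalation of the furan ring. The fallback sets out from 10 and returns at 12. Plain molybdenum-catalysed cycloisomerisation (Mo(CO)6 cat., Et3N, Et2O, hν) gives (2R)-2-(furan-3-yl)-2,3-dihydrofuran F2. Addition of benzenesulfinic acid across the enol ether (PhSO2H, CH2Cl2, rt) gives (2R)-2-(furan-3-yl)-5-(phenylsulfonyl)tetrahydrofuran F3. Its sulfone α-proton is far more acidic than any furan proton, so n-BuLi (THF, −78 °C) followed by Bu3SnCl should give tributyl[(5R)-5-(furan-3-yl)-2-(phenylsulfonyl)tetrahydrofuran-2-yl]stannane F4. Elimination of sulfinate (i-Pr2NEt, CHCl3, 60 °C) then delivers 12.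

Step 8. Singlet oxygen may be consumed in ene reactions at the tetrasubstituted ring alkene and the trisubstituted chain alkenes, or the endoperoxide may fragment toward the other bridgehead and place the carbonyl next to the substituent. The fallback sets out from 8 and returns at 22. C5-selective lithiation of the morpholine α-amino alkoxide of the aldehyde (lithium morpholide, THF, −78 °C; s-BuLi; TMSCl; aqueous work-up) gives 5-(trimethylsilyl)furan-3-carbaldehyde F5. The operations of steps 4 to 7 are then repeated on the silylated series: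
- step 4 conditions give (1R)-1-[5-(trimethylsilyl)furan-3-yl]but-3-yn-1-ol F6;
- step 5 conditions give tributyl{(5R)-5-[5-(trimethylsilyl)furan-3-yl]-4,5-dihydrofuran-2-yl}stannane F7;
- step 6 conditions with 7 give (6R)-3-[(3E)-4-methyl-6-(2,6,6-trimethylcyclohex-1-en-1-yl)hex-3-en-1-yl]-6-[5-(trimethylsilyl)furan-3-yl]-5,6-dihydro-2H-pyran-2-one F8;
- step 7 conditions give (1R,3Z,7E)-4-(hydroxymethyl)-8-methyl-1-[5-(trimethylsilyl)furan-3-yl]-10-(2,6,6-trimethylcyclohex-1-en-1-yl)deca-3,7-dien-1-ol F9.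

The 2-silylfuran is more electron-rich and should react faster with singlet oxygen (O2, hν, Rose Bengal, CH2Cl2/MeOH, −78 °C, no base). Its endoperoxide collapses by silyl migration to oxygen, so the carbonyl can only form at the former C–Si carbon, which leads to 22.

Further compounds
F1 | step 6 | (1R,3Z,7E)-1-(furan-3-yl)-4-iodo-8-methyl-10-(2,6,6-trimethylcyclohex-1-en-1-yl)deca-3,7-dien-1-ol | CC1=C(CC/C(C)=C/CC/C(I)=C/C[C@@H](O)c2ccoc2)C(C)(C)CCC1
F2 | step 5 | (2R)-2-(furan-3-yl)-2,3-dihydrofuran | C1=CC[C@H](c2ccoc2)O1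
F3 | step 5 | (2R)-2-(furan-3-yl)-5-(phenylsulfonyl)tetrahydrofuran (anomeric mixture) | O=S(=O)(c1ccccc1)C1CC[C@H](c2ccoc2)O1
F4 | step 5 | tributyl[(5R)-5-(furan-3-yl)-2-(phenylsulfonyl)tetrahydrofuran-2-yl]stannane | CCCC[Sn](CCCC)(CCCC)C1(S(=O)(=O)c2ccccc2)CC[C@H](c2ccoc2)O1
F5 | step 8 | 5-(trimethylsilyl)furan-3-carbaldehyde | O=Cc1coc([Si](C)(C)C)c1
F6 | step 8 | (1R)-1-[5-(trimethylsilyl)furan-3-yl]but-3-yn-1-ol | C#CC[C@@H](O)c1coc([Si](C)(C)C)c1
F7 | step 8 | tributyl{(5R)-5-[5-(trimethylsilyl)furan-3-yl]-4,5-dihydrofuran-2-yl}stannane | CCCC[Sn](CCCC)(CCCC)C1=CC[C@H](c2coc([Si](C)(C)C)c2)O1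
F8 | step 8 | (6R)-3-[(3E)-4-methyl-6-(2,6,6-trimethylcyclohex-1-en-1-yl)hex-3-en-1-yl]-6-[5-(trimethylsilyl)furan-3-yl]-5,6-dihydro-2H-pyran-2-one | CC1=C(CC/C(C)=C/CCC2=CC[C@H](c3coc([Si](C)(C)C)c3)OC2=O)C(C)(C)CCC1
F9 | step 8 | (1R,3Z,7E)-4-(hydroxymethyl)-8-methyl-1-[5-(trimethylsilyl)furan-3-yl]-10-(2,6,6-trimethylcyclohex-1-en-1-yl)deca-3,7-dien-1-ol | CC1=C(CC/C(C)=C/CC/C(=C/C[C@@H](O)c2coc([Si](C)(C)C)c2)CO)C(C)(C)CCC1
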